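The data come from a simulation for an exercise; noise was put on by code.

the same everywhere: catalyst 10 mM
- south-west: starting material 0.050 M; reagent 0.18 M; second substrate 0.10 M; run made earlier
- south-east: starting material 0.20 M; reagent 0.18 M; second substrate 0.10 M; run made earlier
- violet: starting material 0.10 M; reagent 0.180 M; second substrate 0.100 M; time 6.0 min
- amber: starting material 0.10 M; reagent 0.180 M; second substrate 0.100 M; time 10 min

- south-west (time / min: target / %, starting material / %, side product / %): 0.833: 19.6, 33.8, 47.7; 2.00: 14.5, 13.1, 74.0; 2.50: 14.5, 6.4, 77.8; 4.00: 10.5, 4.0, 84.3
- south-east (time / min: target / %, starting material / %, side product / %): 0.250: 6.4, 68.9, 24.6; 0.667: 5.5, 39.1, 54.8; 1.50: 2.3, 17.9, 75.7; 4.00: 0.7, 8.1, 93.3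

(standard deviation of a reading: 1 percentage point)

* which of these there is most of at the end, counted by the starting material in it, violet (target / starting material / side product)
* which of these there is most of at the end, counted by the starting material in it, amber (target / starting material / side product)
* final amount of the leader among these, as a percentage of the starting material charged, in violet
* final amount of the leader among these, as a percentage of the starting material charged, in amber

- percentages count the starting material that a species holds: one side product counts as two
- the numbers in the tables scatter with a standard deviation of 1 percentage point

The rows of both runs sum to about 100, so the side product holds whatever the remainder U, target plus starting material, does not. The question is how fast U falls. A first estimate takes a fixed half-life: in the south-west run U goes from 27.6% at 2.00 min to 14.5% at 4.00 min, a half-life of 2.15 min. The objection is that the same run began with a half-life of 0.920 min, so the half-life lengthens, as in a second-order decay, where U falls as one over time.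

The better count therefore uses the remainder time θ, U multiplied by the time elapsed, which is 0.552 min at 2.00 min and 0.580 min at 4.00 min in the south-west run. For a second-order decay, with the other charges held, θ scales inversely with the charge of starting material, which gives 0.290 min at 0.10 M. But the south-east run objects: it should show 0.145 min and shows 0.303 min at 1.50 min, twice that. There, however, the reagent, at 0.18 M, stands below the starting material, at 0.20 M, whereas in violet it stands above, at 0.180 M against 0.10 M, as it does in the south-west run, at 0.18 M against 0.050 M. So the south-west value stands, and the south-east value, which gives U of 10.1% in violet, marks the risk. My reckoning gives U of 4.83% in violet and 2.90% in amber, hence side product near 95.2% and 97.1%.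

The forecast names side product at 94% for violet, below this reckoning, and side product at 97% for amber, with target that “drains into side product, faster at higher loading”.

The flask gives side product at 94.7% in violet and side product at 96.9% in amber, from these steps:

    starting material + reagent + catalyst ⇌ catalyst + target (K = 26.0 M⁻¹, k = 10.0 M⁻² s⁻¹)
    starting material + target → side product (k = 1.10 M⁻¹ s⁻¹)
    second substrate + reagent + catalyst → catalyst + second product (k = 6.50 M⁻² s⁻¹)

The forecast agrees with both, and U in violet is 5.32% against the reckoned 4.83%. Amber ends with 21.7% of its reagent free. A neighbouring flask, like amber but with 0.25 M of second substrate, ends otherwise: θ still reckons U at 2.90%, yet U in that flask is 9.90%, its reagent is down to 0.28% of its charge, and its side product stands at 90.1%.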